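**Strategy.** The route rests on disconnecting the C5=C6 bond of the γ-ylidene butenolide (lactone ring C6–C7–C11–C12–O). This enol-lactone alkene is traced back to addition of the acidic butenolide γ-carbon C6 to a C5 aldehyde on quaternary C4, followed by loss of the C5 oxygen. In one operation this closes the oxygen-bridged ten-membered carbocycle (C1–C10) and installs the trisubstituted alkene, using the γ-CH2 acidity of the butenolide and the cis arms of the tetrahydrofuran ring (C1–C4, O). The precursor is a cis-2,5-disubstituted tetrahydrofuran methyl ketal with the non-enolisable C5 aldehyde on C4 and, on C1, the C10–C9–C8 chain ending in a γ-unsubstituted 3-(silyloxymethyl)butenolide, C8 and C13 being TBS ethers.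

Key step: step 17

**Remarks**

- Locants: C1 ketal (finally hemiketal) carbon; C2, C3 ring CH2; C4 methyl-bearing ether carbon; C5 the carbon on C4 that becomes the vinylic CH; C6, C7, C11 the butenolide γ-, β- and α-carbons; C12 lactone carbonyl; C13 the CH2O on C11; C8 oxygen-bearing CH; C9 CH2; C10 methyl-bearing CH.
- Configuration planned for: 1S, 4R, 8R, 10R, side chain 2R, C5=C6 E (C4 and C7 cis).
- Assumption: (S)-2-methylglycidol, (E)-2,3-dibromobut-2-ene-1,4-diol, (S)-4-benzyl-3-propionyloxazolidin-2-one and (R)-3-chloro-2-hydroxy-2-methylpropanoic acid are taken as commercial.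
- Assumption: the two C1 epimers formed in step 7 are separable and interconvert in acidic methanol.
- Design notes:
  - C13 is on the butenolide from the start, because a β-substituted butenolide cannot be hydroxymethylated at C11 later.
  - C10 is set by an auxiliary, since an achiral crotyl reagent cannot control it relative to remote C4.
  - C5 is carried as a PMB ether, so that no second terminal alkene competes when C8 is unveiled.
  - C8 is set by reagent-controlled reduction.

**Route**

Step 1
Reactants: 1 (S)-4-benzyl-3-propionyloxazolidin-2-one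
Product: 2 (S)-4-benzyl-3-[(R)-2-methylpent-4-enoyl]oxazolidin-2-one
Conditions: NaN(SiMe3)2, THF, −78 °C; allyl iodide, −78 → −45 °C
Reagents that add atoms: allyl iodide, C=CCI
Why: Evans auxiliary-controlled enolate alkylation: the chelated (Z)-sodium enolate is allylated on the face away from the benzyl group, which sets C10 (R).

Step 2
Reactants: 2 allylated imide
Product: 3 (R)-N-methoxy-N,2-dimethylpent-4-enamide
Conditions: MeNHOMe·HCl, AlMe3, CH2Cl2, −10 °C → rt
Reagents that add atoms: N,O-dimethylhydroxylamine hydrochloride, CNOC.Cl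
Why: Weinreb amide formation by aluminium amide transamination removes the auxiliary at the exocyclic carbonyl and leaves the α-stereocentre untouched.

Step 3
Reactants: 4 (S)-2-methylglycidol
Product: 5 (R)-2-[(4-methoxybenzyloxy)methyl]-2-methyloxirane
Conditions: NaH, 4-methoxybenzyl chloride, Bu4NI (cat.), THF–DMF, 0 °C → rt
Reagents that add atoms: 4-methoxybenzyl chloride, COc1ccc(CCl)cc1
Why: Williamson etherification of the primary alkoxide protects the future C5 oxygen as a PMB ether while the epoxide, whose quaternary carbon becomes C4 (R), is not opened.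

Step 4
Reactants: 5 PMB epoxide
Product: 6 (R)-1-(4-methoxybenzyloxy)-2-methyl-4-(phenylsulfonyl)butan-2-ol
Conditions: PhSO2Me, n-BuLi, THF, −78 → 0 °C; then 5, 0 °C → rt
Reagents that add atoms: methyl phenyl sulfone, CS(=O)(=O)c1ccccc1
Why: SN2 epoxide opening by the α-sulfonyl carbanion at the unsubstituted CH2 terminus forms C2–C3 and leaves the C4–O bond and its configuration intact.

Step 5
Reactants: 6 hydroxy sulfone; 3 Weinreb amide
Product: 7 β-keto sulfone (C1 ketone, C2 sulfonyl, both C2 epimers)
Conditions: 6, n-BuLi (2.1 equiv), THF, −78 °C; then 3, −78 → −20 °C; aq. NH4Cl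
Reagents that add atoms: none
Why: Acylation of the α-sulfonyl carbanion (used as the alkoxide–carbanion dianion) by the Weinreb amide forms C1–C2 through a chelated tetrahedral intermediate, so neither over-addition nor enolisation at C10 is expected.

Step 6
Reactants: 7 β-keto sulfone
Product: 8 γ-hydroxy ketone (in equilibrium with its cyclic hemiketal)
Conditions: SmI2, THF–MeOH, −78 °C
Reagents that add atoms: none
Why: Reductive desulfonylation of the β-keto sulfone by electron transfer from SmI2 gives a samarium enolate that is protonated at C2, so C10 is not involved.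

Step 7
Reactants: 8 γ-hydroxy ketone
Product: 9 (1S,4R,10R) tetrahydrofuran methyl ketal with C5 PMB ether and terminal alkene
Conditions: PPTS (cat.), MeOH, rt
Reagents that add atoms: methanol, CO
Why: Acid-catalysed ketalisation of the γ-hydroxy ketone through the five-membered oxocarbenium ion closes the tetrahydrofuran; C1 is under thermodynamic control and is expected to form as both epimers, of which the (1S) epimer with the C5 and C10 arms cis is separated and the other is returned to the same conditions.

Step 8
Reactants: 9 methyl ketal alkene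
Product: 10 C8 aldehyde
Conditions: OsO4 (cat.), NaIO4, 2,6-lutidine, dioxane–H2O, rt
Reagents that add atoms: sodium periodate, [Na+].[O-]I(=O)(=O)=O (aldehyde oxygen, passed on through catalytic osmium tetroxide, O=[Os](=O)(=O)=O)
Why: Lemieux–Johnson oxidative cleavage of the only alkene gives the C8 aldehyde, and the lutidine buffer protects the ketal and the PMB ether.

Step 9
Reactants: 11 (E)-2,3-dibromobut-2-ene-1,4-diol
Product: 12 (E)-2,3-dibromo-4-(tert-butyldimethylsilyloxy)but-2-en-1-ol
Conditions: TBSCl, imidazole, DMF, 0 °C (11 in threefold excess)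
Reagents that add atoms: tert-butyldimethylsilyl chloride, CC(C)(C)[Si](C)(C)Cl
Why: Monosilylation of a symmetrical diol used in excess is statistical but clean, and unreacted diol is recovered.

Step 10
Reactants: 12 monosilylated dibromodiol
Product: 13 4-bromo-3-[(tert-butyldimethylsilyloxy)methyl]furan-2(5H)-one
Conditions: PdCl2(PPh3)2 (cat.), CO (3 bar), Et3N, THF, 60 °C
Reagents that add atoms: carbon monoxide, [C-]#[O+]
Why: Palladium-catalysed carbonylative lactonisation of a (Z)-β-bromo allylic alcohol: after oxidative addition of zerovalent palladium and CO insertion only the acyl group syn to the free CH2OH can close the five-membered lactone, which leaves bromine on the β-carbon (C7) and brings C13 in already protected.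

Step 11
Reactants: 10 C8 aldehyde; 13 bromobutenolide
Product: 14 C8 allylic alcohol (both C8 epimers)
Conditions: CrCl2 (4 equiv), NiCl2 (cat.), DMF, rt
Reagents that add atoms: none
Why: Nozaki–Hiyama–Kishi coupling: zerovalent nickel inserts into the β-bromo enoate C–Br bond, transmetallation gives an alkenylchromium species that adds to the aldehyde without touching lactone or ketal, and the C8 epimers that result are converged in steps 12 and 13.

Step 12
Reactants: 14 C8 allylic alcohols
Product: 15 C8 ketone (4-acylbutenolide)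
Conditions: Dess–Martin periodinane, NaHCO3, CH2Cl2, 0 °C → rt
Reagents that add atoms: none
Why: Dess–Martin oxidation under buffered conditions converts both C8 epimers into one 4-acylbutenolide without base-induced enolisation.

Step 13
Reactants: 15 C8 ketone
Product: 16 (8R)-allylic alcohol
Conditions: (S)-2-methyl-CBS-oxazaborolidine (cat.), catecholborane, toluene, −78 °C
Reagents that add atoms: none
Why: Corey–Bakshi–Shibata reduction: the (S)-oxazaborolidine–borane complex delivers hydride to the ketone face that leaves the butenolide alkenyl group as the large substituent, which sets C8 (R), and catecholborane at −78 °C favours 1,2-reduction.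

Step 14
Reactants: 16 (8R)-alcohol
Product: 17 C8,C13-bis-TBS ether with C5 PMB ether
Conditions: TBSOTf, 2,6-lutidine, CH2Cl2, −78 °C
Reagents that add atoms: tert-butyldimethylsilyl triflate, CC(C)(C)[Si](C)(C)OS(=O)(=O)C(F)(F)F
Why: Silylation with the silyl triflate and a hindered pyridine base protects the hindered allylic alcohol under conditions that leave ketals and the butenolide untouched.

Step 15
Reactants: 17 PMB ether
Product: 18 C5 primary alcohol
Conditions: DDQ, CH2Cl2–pH 7 buffer, 0 °C → rt
Reagents that add atoms: none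
Why: Oxidative PMB ether cleavage by DDQ proceeds through the benzylic oxocarbenium ion and water, and silyl ethers, ketal and the electron-poor butenolide are inert.

Step 16
Reactants: 18 C5 alcohol
Product: 19 C5 aldehyde (key-step precursor)
Conditions: Dess–Martin periodinane, NaHCO3, CH2Cl2, rt
Reagents that add atoms: none
Why: Dess–Martin oxidation gives an α-alkoxy aldehyde on quaternary C4 that has no α-hydrogen and therefore cannot epimerise or enolise.

Step 17
Reactants: 19 C5 aldehyde tethered to the γ-unsubstituted butenolide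
Product: 22 bridged methyl ketal (5E)-ylidene butenolide bis-TBS ether, via 2-silyloxyfuran 20 (not isolated), via silyl aldol adduct 21 (not isolated)
Conditions: TBSOTf (3 equiv), Et3N (6 equiv), CH2Cl2 (1 mM), −78 → 0 °C; then DBU, 0 °C → rt
Reagents that add atoms: none
Why: Proposed new method: TBSOTf and Et3N turn the γ-CH2 butenolide into 2-silyloxyfuran 20, the silyl triflate also activates the non-enolisable C5 aldehyde, and C6 attacks C5 through an open transition state (vinylogous Mukaiyama aldol) to give silyl aldol adduct 21, from which DBU removes the acidic C6 hydrogen and expels silanolate by an E1cB pathway to form C5=C6. The closest known reactions are the intermolecular one-pot conversion of butenolides and aldehydes into γ-alkylidene butenolides by silyl triflate, amine and DBU, and silylative cycloaldolisations of aldehyde-tethered butenolides that close five- to seven-membered rings; closure of a ten-membered ring is the untested part. The ring closes in exo-trig mode, ten-membered through carbon and nine-membered when counted through the ether bridge, and is run at high dilution. No stereocentre survives the step as new: the C5 and C6 centres of 21 are erased on elimination, C4 carries no hydrogen and the aldehyde cannot enolise. The step needs ring closure to outrun oligomerisation and needs the ring-cis (5E) alkene; the cis-2,5 arms on the tetrahydrofuran ketal hold C5 and C6 on one face, and only the geometry with C4 and C7 cis can be spanned by the C8–C10 chain. Et3N is kept in excess over TBSOTf and the temperature low so that the C1 methyl ketal and the C13 silyl ether are not ionised.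

Step 18
Reactants: 22 bis-TBS ether
Product: 23 C8,C13-diol (methyl ketal retained)
Conditions: HF·pyridine, pyridine, THF, 0 °C → rt
Reagents that add atoms: none
Why: Fluoride-mediated desilylation with buffered HF·pyridine is non-basic, so C8 is not epimerised through the vinylogous enolate, and anhydrous, so the methyl ketal stays.

Step 19
Reactants: 23 diol
Product: 24 C13 acetate with free C8 hydroxyl
Conditions: AcCl, 2,4,6-collidine, CH2Cl2, −78 °C
Reagents that add atoms: acetyl chloride, CC(=O)Cl
Why: Chemoselective acylation: acetyl chloride with collidine at low temperature acetylates the primary allylic C13 hydroxyl much faster than the hindered secondary C8 hydroxyl.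

Step 20
Reactants: 25 (R)-3-chloro-2-hydroxy-2-methylpropanoic acid
Product: 27 (R)-3-chloro-2-methyl-2-(triethylsilyloxy)propanoic acid, via bis-triethylsilyl derivative 26 (not isolated)
Conditions: TESOTf (2.5 equiv), 2,6-lutidine, CH2Cl2, 0 °C; then H2O–THF, 0 °C
Reagents that add atoms: triethylsilyl triflate, CC[Si](CC)(CC)OS(=O)(=O)C(F)(F)F
Why: Exhaustive silylation followed by hydrolysis of the labile silyl ester protects the tertiary hydroxyl, so that the activated acid cannot self-acylate or close to an epoxide.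

Step 21
Reactants: 24 C13 acetate; 27 protected side-chain acid
Product: 29 C8 ester of 24 bearing the TES-protected side chain, via mixed anhydride 28 (not isolated)
Conditions: 27, 2,4,6-trichlorobenzoyl chloride, Et3N, toluene, rt; then 24, DMAP, rt
Reagents that add atoms: none
Why: Yamaguchi esterification: the mixed anhydride and DMAP give an acylpyridinium ion that acylates the C8 hydroxyl with retention at C8, and the quaternary side-chain stereocentre cannot epimerise.

Step 22
Reactants: 29 protected ester
Product: 30 CNP0414417.2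
Conditions: aq. HF, MeCN, 0 °C → rt
Reagents that add atoms: water, O
Why: Acid-catalysed ketal hydrolysis through the C1 oxocarbenium ion gives the hemiketal, whose configuration (1S) is dictated by the bridged ring, and the same medium cleaves the tertiary TES ether while acetate, chloro ester and enol lactone are stable.

**Compound list**

1 | (S)-4-benzyl-3-propionyloxazolidin-2-one | O=C1OC[C@H](Cc2ccccc2)N1C(=O)CC | starting material
2 | (S)-4-benzyl-3-[(R)-2-methylpent-4-enoyl]oxazolidin-2-one | O=C1OC[C@H](Cc2ccccc2)N1C(=O)[C@H](C)CC=C | intermediate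
3 | (R)-N-methoxy-N,2-dimethylpent-4-enamide | C=CC[C@@H](C)C(=O)N(C)OC | intermediate
4 | (S)-2-methylglycidol, (S)-(2-methyloxiran-2-yl)methanol | OC[C@@]1(C)CO1 | starting material
5 | (R)-2-[(4-methoxybenzyloxy)methyl]-2-methyloxirane | COc1ccc(COC[C@@]2(C)CO2)cc1 | intermediate
6 | (R)-1-(4-methoxybenzyloxy)-2-methyl-4-(phenylsulfonyl)butan-2-ol | COc1ccc(COC[C@](C)(O)CCS(=O)(=O)c2ccccc2)cc1 | intermediate
7 | (2R,6R)-2-hydroxy-1-(4-methoxybenzyloxy)-2,6-dimethyl-4-(phenylsulfonyl)non-8-en-5-one, both epimers at the sulfonyl carbon | C=CC[C@@H](C)C(=O)C(S(=O)(=O)c1ccccc1)C[C@@](C)(O)COCc1ccc(OC)cc1 | intermediate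
8 | (2R,6R)-2-hydroxy-1-(4-methoxybenzyloxy)-2,6-dimethylnon-8-en-5-one, open form of its cyclic hemiketal | C=CC[C@@H](C)C(=O)CC[C@@](C)(O)COCc1ccc(OC)cc1 | intermediate
9 | (2S,5R)-2-methoxy-5-[(4-methoxybenzyloxy)methyl]-5-methyl-2-[(R)-pent-4-en-2-yl]tetrahydrofuran (1S,4R,10R in route locants) | COc1ccc(COC[C@@]2(C)CC[C@](OC)(O2)[C@H](C)CC=C)cc1 | intermediate
10 | (R)-3-{(2S,5R)-2-methoxy-5-[(4-methoxybenzyloxy)methyl]-5-methyltetrahydrofuran-2-yl}butanal | COc1ccc(COC[C@@]2(C)CC[C@](OC)(O2)[C@H](C)CC=O)cc1 | intermediate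
11 | (E)-2,3-dibromobut-2-ene-1,4-diol | OC/C(Br)=C(Br)/CO | starting material
12 | (E)-2,3-dibromo-4-(tert-butyldimethylsilyloxy)but-2-en-1-ol | CC(C)(C)[Si](C)(C)OC/C(Br)=C(Br)/CO | intermediate
13 | 4-bromo-3-[(tert-butyldimethylsilyloxy)methyl]furan-2(5H)-one | CC(C)(C)[Si](C)(C)OCC1=C(Br)COC1=O | intermediate
14 | 3-[(tert-butyldimethylsilyloxy)methyl]-4-[(3R)-1-hydroxy-3-{(2S,5R)-2-methoxy-5-[(4-methoxybenzyloxy)methyl]-5-methyltetrahydrofuran-2-yl}butyl]furan-2(5H)-one, both C8 epimers | COc1ccc(COC[C@@]2(C)CC[C@](OC)(O2)[C@H](C)CC(O)C3=C(CO[Si](C)(C)C(C)(C)C)C(=O)OC3)cc1 | intermediate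
15 | C8 ketone of 14, 4-[(3R)-3-{tetrahydrofuran ketal}butanoyl]-3-[(tert-butyldimethylsilyloxy)methyl]furan-2(5H)-one | COc1ccc(COC[C@@]2(C)CC[C@](OC)(O2)[C@H](C)CC(=O)C3=C(CO[Si](C)(C)C(C)(C)C)C(=O)OC3)cc1 | intermediate
16 | (8R)-alcohol, 4-[(1R,3R)-1-hydroxy-3-{(2S,5R)-2-methoxy-5-[(4-methoxybenzyloxy)methyl]-5-methyltetrahydrofuran-2-yl}butyl]-3-[(tert-butyldimethylsilyloxy)methyl]furan-2(5H)-one | COc1ccc(COC[C@@]2(C)CC[C@](OC)(O2)[C@H](C)C[C@@H](O)C3=C(CO[Si](C)(C)C(C)(C)C)C(=O)OC3)cc1 | intermediate
17 | C8 TBS ether of 16 (1S,4R,8R,10R; C5 PMB ether, C13 TBS ether) | COc1ccc(COC[C@@]2(C)CC[C@](OC)(O2)[C@H](C)C[C@@H](O[Si](C)(C)C(C)(C)C)C3=C(CO[Si](C)(C)C(C)(C)C)C(=O)OC3)cc1 | intermediate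
18 | C5 primary alcohol (hydroxymethyl on C4), C8 and C13 TBS ethers | OC[C@@]1(C)CC[C@](OC)(O1)[C@H](C)C[C@@H](O[Si](C)(C)C(C)(C)C)C2=C(CO[Si](C)(C)C(C)(C)C)C(=O)OC2 | intermediate
19 | key-step precursor, (2R,5S)-5-methoxy-2-methyltetrahydrofuran-2-carbaldehyde carrying on C5 the (2R,4R)-4-(tert-butyldimethylsilyloxy)-4-{3-[(tert-butyldimethylsilyloxy)methyl]-2-oxo-2,5-dihydrofuran-4-yl}butan-2-yl group | O=C[C@@]1(C)CC[C@](OC)(O1)[C@H](C)C[C@@H](O[Si](C)(C)C(C)(C)C)C2=C(CO[Si](C)(C)C(C)(C)C)C(=O)OC2 | intermediate
20 | 2-(tert-butyldimethylsilyloxy)furan of 19 (furan C3 bears CH2OTBS, C4 bears C8) | O=C[C@@]1(C)CC[C@](OC)(O1)[C@H](C)C[C@@H](O[Si](C)(C)C(C)(C)C)c2coc(O[Si](C)(C)C(C)(C)C)c2CO[Si](C)(C)C(C)(C)C | intermediate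
21 | macrocyclic silyl aldol adduct, C5 OTBS and C6 H, epimers at C5 and C6 | CC(C)(C)[Si](C)(C)OCC1=C2C(OC1=O)C(O[Si](C)(C)C(C)(C)C)[C@@]3(C)CC[C@](OC)(O3)[C@H](C)C[C@H]2O[Si](C)(C)C(C)(C)C | intermediate
22 | (1S,4R,5E,8R,10R)-8,13-bis(tert-butyldimethylsilyloxy)-1-methoxy-1,4-epoxygermacra-5,7(11)-dien-12,6-olide | CC(C)(C)[Si](C)(C)OCC1=C2/C(=C\[C@@]3(C)CC[C@](OC)(O3)[C@H](C)C[C@H]2O[Si](C)(C)C(C)(C)C)OC1=O | intermediate
23 | (1S,4R,5E,8R,10R)-8,13-dihydroxy-1-methoxy-1,4-epoxygermacra-5,7(11)-dien-12,6-olide | OCC1=C2/C(=C\[C@@]3(C)CC[C@](OC)(O3)[C@H](C)C[C@H]2O)OC1=O | intermediate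
24 | (1S,4R,5E,8R,10R)-13-acetoxy-8-hydroxy-1-methoxy-1,4-epoxygermacra-5,7(11)-dien-12,6-olide | CC(=O)OCC1=C2/C(=C\[C@@]3(C)CC[C@](OC)(O3)[C@H](C)C[C@H]2O)OC1=O | intermediate
25 | (R)-3-chloro-2-hydroxy-2-methylpropanoic acid | O=C(O)[C@@](C)(O)CCl | starting material
26 | triethylsilyl (R)-3-chloro-2-methyl-2-(triethylsilyloxy)propanoate | CC[Si](CC)(CC)OC(=O)[C@@](C)(O[Si](CC)(CC)CC)CCl | intermediate
27 | (R)-3-chloro-2-methyl-2-(triethylsilyloxy)propanoic acid | O=C(O)[C@@](C)(O[Si](CC)(CC)CC)CCl | intermediate
28 | mixed anhydride of 27 with 2,4,6-trichlorobenzoic acid | O=C(OC(=O)c1c(Cl)cc(Cl)cc1Cl)[C@@](C)(O[Si](CC)(CC)CC)CCl | intermediate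
29 | (1S,4R,5E,8R,10R)-13-acetoxy-8-[(R)-3-chloro-2-methyl-2-(triethylsilyloxy)propanoyloxy]-1-methoxy-1,4-epoxygermacra-5,7(11)-dien-12,6-olide | CC(=O)OCC1=C2/C(=C\[C@@]3(C)CC[C@](OC)(O3)[C@H](C)C[C@H]2OC(=O)[C@@](C)(O[Si](CC)(CC)CC)CCl)OC1=O | intermediate
30 | CNP0414417.2, (1S,4R,5E,8R,10R)-13-acetoxy-8-[(R)-3-chloro-2-hydroxy-2-methylpropanoyloxy]-1-hydroxy-1,4-epoxygermacra-5,7(11)-dien-12,6-olide | CC(=O)OCC1=C2/C(=C\[C@@]3(C)CC[C@](O)(O3)[C@H](C)C[C@H]2OC(=O)[C@@](C)(O)CCl)OC1=O | target

**Totals**

Total step count: 22. Longest linear sequence: 17 steps (steps 1, 2, 5–8, 11–19, 21, 22).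

**Three steps most likely to fail**

1. Step 17 (proposed new method). Intermolecular aldol oligomerisation may outrun closure of the strained ten-membered ring. The silyl triflate may ionise the C1 methyl ketal or the C13 silyloxy group of the silyloxyfuran. Elimination from the silyl aldol may be slow in the bridged ring. The fallback uses known chemistry and makes the same C5=C6 bond by intramolecular Horner–Wadsworth–Emmons olefination; it sets out from 17 and returns to the route at 22. The silyloxyfuran made from 17 (TBSOTf, Et3N) is brominated at C6 with NBS to give the γ-bromobutenolide F1. Michaelis–Arbuzov reaction with P(OEt)3 gives the γ-phosphonate F2. DDQ releases the C5 alcohol F3, and Dess–Martin oxidation gives the phosphonate aldehyde F4. LiCl and DBU in MeCN at high dilution then close the ring to 22.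

2. Step 10. After oxidative addition the second bromide may be lost to give the alkyne. Carbonylation at the C–Br bond that has no hydroxyl partner may lead to intermolecular esters. The product bromide may undergo further oxidative addition. The fallback brings C13 in after the coupling; it sets out from 10 and returns at 14. Nozaki–Hiyama–Kishi coupling of 10 with commercial 3,4-dibromofuran-2(5H)-one (CrCl2, NiCl2 cat.) should engage the more reactive β-bromide and give the 3-bromo-4-(1-hydroxyalkyl)butenolide F5. Stille coupling of the remaining α-bromide with Bu3SnCH2OH and Pd(PPh3)4 gives the C8,C13-diol F6. Selective silylation of the primary hydroxyl (TBSCl, imidazole, 0 °C) gives 14.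

3. Step 13. Facial discrimination may be poor because both ketone substituents are bulky. Hydride may add in conjugate fashion to the doubly activated alkene. The acylbutenolide may enolise toward C6. The fallback replaces reagent-controlled reduction by separation and inversion; it sets out from 14 and returns at 16. Chromatography of 14 gives 16 directly and its epimer, the (8S)-alcohol F7. Mitsunobu inversion of F7 (4-nitrobenzoic acid, PPh3, DIAD) gives the (8R)-4-nitrobenzoate F8. Mild methanolysis (K2CO3 cat., MeOH, 0 °C) gives 16.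

Further compounds
F1 | step 17 | C6-bromo derivative of 17 (γ-bromobutenolide, C6 epimers) | COc1ccc(COC[C@@]2(C)CC[C@](OC)(O2)[C@H](C)C[C@@H](O[Si](C)(C)C(C)(C)C)C3=C(CO[Si](C)(C)C(C)(C)C)C(=O)OC3Br)cc1
F2 | step 17 | C6 diethyl phosphonate of 17 (C6 epimers) | COc1ccc(COC[C@@]2(C)CC[C@](OC)(O2)[C@H](C)C[C@@H](O[Si](C)(C)C(C)(C)C)C3=C(CO[Si](C)(C)C(C)(C)C)C(=O)OC3P(=O)(OCC)OCC)cc1
F3 | step 17 | C5 alcohol of the C6 phosphonate | OC[C@@]1(C)CC[C@](OC)(O1)[C@H](C)C[C@@H](O[Si](C)(C)C(C)(C)C)C2=C(CO[Si](C)(C)C(C)(C)C)C(=O)OC2P(=O)(OCC)OCC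
F4 | step 17 | C5 aldehyde of the C6 phosphonate | O=C[C@@]1(C)CC[C@](OC)(O1)[C@H](C)C[C@@H](O[Si](C)(C)C(C)(C)C)C2=C(CO[Si](C)(C)C(C)(C)C)C(=O)OC2P(=O)(OCC)OCC
F5 | step 10 | 3-bromo-4-[(3R)-1-hydroxy-3-{tetrahydrofuran ketal}butyl]furan-2(5H)-one, C8 epimers | COc1ccc(COC[C@@]2(C)CC[C@](OC)(O2)[C@H](C)CC(O)C3=C(Br)C(=O)OC3)cc1
F6 | step 10 | 3-(hydroxymethyl) analogue of 14, C8,C13-diol, C8 epimers | COc1ccc(COC[C@@]2(C)CC[C@](OC)(O2)[C@H](C)CC(O)C3=C(CO)C(=O)OC3)cc1
F7 | step 13 | (8S)-epimer of 16 | COc1ccc(COC[C@@]2(C)CC[C@](OC)(O2)[C@H](C)C[C@H](O)C3=C(CO[Si](C)(C)C(C)(C)C)C(=O)OC3)cc1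
F8 | step 13 | (8R)-4-nitrobenzoate of 16 | COc1ccc(COC[C@@]2(C)CC[C@](OC)(O2)[C@H](C)C[C@@H](OC(=O)c4ccc(cc4)[N+](=O)[O-])C3=C(CO[Si](C)(C)C(C)(C)C)C(=O)OC3)cc1
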